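Slowness comes first here: X is an intermediate, made from Q over G and lost to D, and that loss has a half-life of 2.48 h.

    X → D (k1 = 0.28 h⁻¹)
    Q + G → X + G, rate k2*[Q]^1.5*[G]/(1 + ([Q]/Kh2)^1.5) (Kh2 = 0.055 M, k2 = 4.5 × 10⁵ M⁻¹·⁵ h⁻¹)

| setting | dawn | spring | dusk |
|---|---|---|---|
| Q | 35 mM | 35 mM | 35 mM |
| G | 18 µM | 27 µM | 40 µM |
| time | 5.0 h | 5.0 h | 5.0 h |

- which of the two there is more of at the end, dawn (D / X)
- which of the two there is more of at the end, spring (D / X)
- which of the two there is more of at the end, dusk (D / X)
- how much X is there at the end, in percent of the Q charged: dawn
- how much X is there at the end, in percent of the Q charged: spring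
- how much X is there at the end, in percent of the Q charged: dusk

1. Main step alone. G is not consumed, so the rate law integrates by hand. Let L be the share of Q left at the reading, reckoned with the small Q left dropped from the term of the integral that is linear in Q. L comes to 4.86 % in dawn, 2.42 % in spring and 1.19 % in dusk. The same integral gives t_h, the time to turn half of Q, which goes inversely with G: 0.714 h, 0.476 h and 0.321 h. In spring, Q starts turning at 1.51 h⁻¹, faster than the 0.28 h⁻¹ at which X is lost.

2. Add X → D. The scheme runs one way, so its end state is D, and what matters is how far along the flask is at 5.0 h. That span is 2.02 half-lives, so 24.7 % of any X born at the start is still X. This is the survival factor S: the exponential of minus the rate constant times the time elapsed.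

3. The rest: X is born late. My reckoning places the whole birth of X at t_h, so the turned share survives over the shorter span. That gives X at 28.7 % in dawn, 27.5 % in spring and 26.7 % in dusk. What is turned and is not X is D: 66.5 % in dawn, 70.1 % in spring and 72.1 % in dusk, each more than the X reckoned for that flask , so D leads.

4. The forecast chose D, D, D and put X at 33 %, 31 % and 29 %, each higher than my reckoning for that flask ; its ground for the fall from dawn to dusk reads “More enzyme only forms X earlier and gives it longer to decay”.

5. The simulation gives X 32.6 % against D 62.6 % in dawn, 30.7 % against 66.9 % in spring, and 29.1 % against 69.7 % in dusk.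

In dawn, X stands far below the Q turned because X goes on to D: with that step taken away, dawn ends at 95.2 % X, not 32.6 %. Spring lands 3.2 percentage points above my single-birth reckoning, and dusk, the lowest, still holds more than S. Spring read at 12 h has S down to 3.47 %, and that flask holds X at 4.90 %.

The constants are made up; the run is a simulation.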